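**Plan**

1. Retrosynthetic cuts: the two aryl–CHO bonds and C1′–Ph last; then C1–O and C4–C1′ of the oxepane (oxa-Michael addition and enolate addition to an o-quinone methide, both enabled by a temporary C3 ketone); then C7–C11 of the cyclopropane; then C9–C10 and C6–C7 of the cycloheptane together; then C1–C5 of the cyclopentane.
2. Enabling feature: in the seven-membered ring, C10–C1–C5–C6 can be a 1,3-diene that is exocyclic to the cyclopentane and therefore locked s-cis, and C7–C8–C9 can be an oxyallyl cation. The C8 carbonyl left by the cycloaddition acidifies C7, which then closes the gem-dimethylcyclopropane onto C11 (already on C6), and is removed afterwards.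
3. Forward order: five-membered ring (zirconocene diyne cyclisation) → seven-membered ring ((4+3) cycloaddition) → cyclopropane → enone → oxepane → phenyl at C1′ → formyl groups.
4. Stereochemistry: one bought stereocentre, (R)-but-3-yn-2-ol, becomes C4–CH3 and sets C3 (anti propargylation). These two shield one diene face, so the (4+3) step sets C10 and C6 together. C7 follows from cis ring fusion, C5 from equilibration (C4 trans to C11), C4 is re-set by alkylation trans to C6, C1 by the tether, and C1′ by exo attack on the bridged benzylic cation.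

Key step: step 7

Remark: skeletal atoms carry aromadendrane numbers (C1/C5 ring fusion, C2–C4 five-membered ring, C6–C10 seven-membered ring, C11 cyclopropane carbon, C1′ benzylic carbon); in the target O-1, H-5, C1′, CH3 on C10 and C11 lie on one face and CH3 on C4, H-6, H-7, H-10 on the other; compounds 1, 3, 7, 11 and 19 are taken as commercial.

**Route**

Step 1
Reactants: 1 (R)-but-3-yn-2-ol
Product: 2 (R)-but-3-yn-2-yl methanesulfonate
Conditions: MsCl, Et3N, CH2Cl2, −78 → 0 °C
Reagents that add atoms: methanesulfonyl chloride, CS(=O)(=O)Cl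
Why: O-sulfonylation of a secondary propargylic alcohol, which does not touch the stereocentre.

Step 2
Reactants: 3 pent-3-yn-1-ol
Product: 4 pent-3-ynal
Conditions: DMP, CH2Cl2, 0 °C; filtered through basic alumina and used at once in solution
Reagents that add atoms: none
Why: Dess–Martin oxidation under neutral conditions, chosen because the β,γ-alkynyl aldehyde isomerises to the allenal with acid or base.

Step 3
Reactants: 4 pent-3-ynal; 2 (R)-but-3-yn-2-yl methanesulfonate
Product: 5 (3S,4R)-3-methylocta-1,6-diyn-4-ol (anti)
Conditions: Pd(OAc)2 (5 mol %), PPh3, Et2Zn, THF, −78 → −20 °C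
Reagents that add atoms: none
Why: Marshall propargylation: zerovalent palladium displaces the mesylate anti (SN2′), transmetalation gives a chiral allenylzinc, and its addition to the aldehyde through a cyclic SE2′ transition state should transfer the stereocentre with inversion to the methyl-bearing carbon (C4) and set the carbinol carbon (C3) anti to it.

Step 4
Reactants: 5 (3S,4R)-3-methylocta-1,6-diyn-4-ol
Product: 6 triethyl{[(3S,4R)-3-methylocta-1,6-diyn-4-yl]oxy}silane
Conditions: TESCl, imidazole, DMF, 0 °C
Reagents that add atoms: chlorotriethylsilane, CC[Si](Cl)(CC)CC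
Why: Silylation of the secondary alcohol protects it from the organometallic and cationic steps and adds bulk on the face that is to be shielded in step 7.

Step 5
Reactants: 6 triethyl{[(3S,4R)-3-methylocta-1,6-diyn-4-yl]oxy}silane; 7 2-bromopropene
Product: 8 triethyl{[(5S,6R)-2,5-dimethyldec-1-ene-3,8-diyn-6-yl]oxy}silane
Conditions: Pd(PPh3)2Cl2 (cat.), CuI (cat.), i-Pr2NH, THF, 25 °C
Reagents that add atoms: none
Why: Sonogashira coupling of the terminal alkyne with a vinyl bromide brings in C11 as an isopropenyl group; the internal alkyne and the silyl ether are inert.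

Step 6
Reactants: 8 triethyl{[(5S,6R)-2,5-dimethyldec-1-ene-3,8-diyn-6-yl]oxy}silane
Product: 10 triethyl{[(1R,2S,3E,4E)-4-ethylidene-2-methyl-3-(2-methylprop-2-en-1-ylidene)cyclopentyl]oxy}silane, via zirconacyclopentadiene 9 (not isolated)
Conditions: Cp2ZrCl2, n-BuLi (2 equiv), THF, −78 °C; then 8, −78 → 25 °C; then AcOH, 0 °C
Reagents that add atoms: none
Why: Zirconocene-mediated oxidative cyclisation of a 1,6-diyne gives the bicyclic zirconacyclopentadiene, and protonolysis of both C–Zr bonds with retention leaves H-10 and H-6 on the inside, so the (E,E)-1,2-dialkylidenecyclopentane should form with methyl and isopropenyl pointing outward.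

Step 7
Reactants: 10 triethyl{[(1R,2S,3E,4E)-4-ethylidene-2-methyl-3-(2-methylprop-2-en-1-ylidene)cyclopentyl]oxy}silane; 11 2-methoxyallyl bromide
Product: 13 3-hydroxy-6-isopropenyl-4,10-dimethylhydroazul-1(5)-en-8-one (3-OH cis to 4-CH3; H-6 cis to H-10), via enol ether cycloadduct 12 (not isolated)
Conditions: AgOCOCF3, Na2CO3, CH2Cl2, −78 → 0 °C, dark; then 1 M HCl, THF, 25 °C
Reagents that add atoms: water, O
Why: AgOCOCF3 takes bromide from 11 to give the 2-methoxyallyl cation, which adds with its two CH2 termini to C10 and C6 of the s-cis diene (concerted, or by attack at C10 then closure of the enol ether carbon on C6), and acid then hydrolyses the methyl enol ether to the C8 ketone and cleaves the TES ether. The closest known reaction type is the (4+3) cycloaddition of 2-alkoxyallyl (oxyallyl) cations with 1,3-dienes to cyclohept-4-enones. The seven-membered ring is closed by intermolecular (4+3) cycloaddition in which the C9–C10 and C6–C7 bonds both form, C1=C5 being left as the ring-fusion alkene. C10 and C6 are set relative to each other by addition of both termini to one face of the (E,E)-diene, whose methyl and isopropenyl groups point outward so that H-10 and H-6 end cis. Their absolute sense comes from the C4 methyl and the cis C3 silyloxy group, which cover one face of the planar diene and send the cation to the other. The step needs periselectivity for the cyclopentane-locked diene over the C5=C6–C11=CH2 diene and over (3+2) closure, and the enforced s-cis geometry and higher substitution of the exocyclic diene are expected to secure it.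

Step 8
Reactants: 13 3-hydroxy-6-isopropenyl-4,10-dimethylhydroazul-1(5)-en-8-one
Product: 14 6-(2-chloropropan-2-yl)-3-hydroxy-4,10-dimethylhydroazul-1(5)-en-8-one
Conditions: Co(BF4)2·6H2O (cat.), N,N′-bis(3,5-di-tert-butylsalicylidene)ethylenediamine (cat.), t-BuOOH (cat.), PhSiH3, TsCl, EtOH, 25 °C
Reagents that add atoms: p-toluenesulfonyl chloride, Cc1ccc(cc1)S(Cl)(=O)=O
Why: Markovnikov hydrochlorination by hydrogen-atom transfer from a cobalt hydride to the 1,1-disubstituted alkene and chlorine transfer from TsCl to the tertiary C11 radical; the tetrasubstituted C1=C5 alkene reacts far more slowly in hydrogen-atom transfer and the ketone and alcohol are inert.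

Step 9
Reactants: 14 6-(2-chloropropan-2-yl)-3-hydroxy-4,10-dimethylhydroazul-1(5)-en-8-one
Product: 15 3-hydroxyaromadendr-1(5)-en-8-one (H-6 cis to H-7)
Conditions: KOt-Bu, t-BuOH–THF, 0 → 25 °C
Reagents that add atoms: none
Why: Intramolecular enolate alkylation (1,3-elimination, 3-exo-tet), the reaction by which dihydrocarvone hydrohalides give carone: the C7 enolate displaces the tertiary chloride on C11, and since the cyclopropane can only be cis-fused the new stereocentre C7 follows C6.

Step 10
Reactants: 15 3-hydroxyaromadendr-1(5)-en-8-one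
Product: 16 aromadendr-1(5)-en-3-ol (3-OH cis to 4-CH3)
Conditions: N2H4·H2O, KOH, diethylene glycol, 130 °C then 200 °C
Reagents that add atoms: none
Why: Wolff–Kishner reduction removes the C8 carbonyl once it has served; cyclopropyl ketones are reduced without ring opening, and the alkene and alcohol tolerate the base.

Step 11
Reactants: 16 aromadendr-1(5)-en-3-ol
Product: 18 aromadendr-1-en-3-one (H-5 on the face of C11, trans to H-6; 4-CH3 unchanged), via deconjugated enone 17 (not isolated)
Conditions: DMP, CH2Cl2, 0 °C; then pyrrolidine (20 mol %), AcOH (20 mol %), 25 °C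
Reagents that add atoms: none
Why: Dess–Martin oxidation gives the β,γ-enone, and amine catalysis moves the double bond into conjugation through the dienamine on the unsubstituted C2 side (the C4 side is disfavoured by allylic strain with the C4 methyl) with γ-protonation at C5, where reversible protonation should let C5 settle with C4 trans to the cyclopropane carbon C11.

Step 12
Reactants: 19 3,5-bis(benzyloxy)phenol
Product: 20 3,5-bis(benzyloxy)-2-[(dimethylamino)methyl]phenol
Conditions: CH2=NMe2+ I−, K2CO3, CH2Cl2, 25 °C
Reagents that add atoms: N,N-dimethylmethyleneiminium iodide, C=[N+](C)C.[I-]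
Why: Mannich aminomethylation with a preformed iminium salt, expected ortho to the hydroxyl at the position flanked by OH and OBn and not at the more hindered position between the two benzyloxy groups.

Step 13
Reactants: 20 3,5-bis(benzyloxy)-2-[(dimethylamino)methyl]phenol
Product: 21 [2,4-bis(benzyloxy)-6-hydroxybenzyl]trimethylammonium iodide
Conditions: MeI, acetone, 25 °C
Reagents that add atoms: iodomethane, CI
Why: Quaternisation turns the amine into a leaving group for base-induced release of the o-quinone methide; the phenol is not methylated without base.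

Step 14
Reactants: 18 aromadendr-1-en-3-one; 21 [2,4-bis(benzyloxy)-6-hydroxybenzyl]trimethylammonium iodide
Product: 24 bridged ketone (4-[2,4-bis(benzyloxy)-6-oxybenzyl]aromadendran-3-one with the phenolic oxygen bonded to C1; O-1, H-5 and C1′ on one face), via o-quinone methide 22 (not isolated), via Michael adduct phenol 23 (not isolated)
Conditions: 18, LDA, THF, −78 °C; add 21 pretreated with LiHMDS (1 equiv) in THF–DMPU, −78 → 25 °C; then MeOH, K2CO3 (cat.), 40 °C
Reagents that add atoms: none
Why: Kinetic deprotonation gives the C3=C4 enolate, which adds to the o-quinone methide released from the phenoxide of 21 (Michael addition) on the cyclopentenone face opposite to C6, and in methanol the freed phenoxide closes the oxepane by intramolecular oxa-Michael addition to C1 from the only face the tether can reach, which sets C4 and C1.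

Step 15
Reactants: 24 bridged ketone
Product: 26 bridged ether (3-deoxo-24), via tosylhydrazone 25 (not isolated)
Conditions: TsNHNH2, MeOH, 60 °C; then catecholborane, CHCl3, 0 °C; NaOAc·3H2O, 60 °C
Reagents that add atoms: none
Why: Tosylhydrazone formation, hydride reduction with catecholborane and loss of sulfinate and N2 replace the carbonyl by CH2 under near-neutral conditions, which avoids the retro-oxa-Michael reaction that strong base would cause in the β-aryloxy ketone.

Step 16
Reactants: 26 bridged ether
Product: 27 C1′-methoxy bridged ether (OMe on the face of the C4 methyl)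
Conditions: DDQ, CH2Cl2–MeOH (10:1), 0 °C
Reagents that add atoms: methanol, CO
Why: DDQ removes hydride from benzylic C1′, which is ortho and para to three oxygen substituents, and methanol traps the cation on the open face of the bridged ring to give a benzylic ether ready for ionisation.

Step 17
Reactants: 27 C1′-methoxy bridged ether
Product: 28 O,O′-dibenzyl bis(deformyl)psiguadial A
Conditions: PhMgBr, CuBr·SMe2 (cat.), BF3·OEt2, CH2Cl2–Et2O, −78 → −20 °C
Reagents that add atoms: phenylmagnesium bromide, Br[Mg]c1ccccc1
Why: Lewis-acid mediated substitution of a benzylic ether by an organocopper reagent: BF3 regenerates the cation and the phenyl group should add from the less hindered face, syn to the one-atom bridge C5 and away from the C2–C3 bridge, which sets C1′ with phenyl on the side of the C4 methyl.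

Step 18
Reactants: 28 O,O′-dibenzyl bis(deformyl)psiguadial A
Product: 29 bis(deformyl)psiguadial A (free resorcinol)
Conditions: H2 (1 atm), Pd/C, EtOAc–MeOH, 25 °C
Reagents that add atoms: none
Why: Hydrogenolysis of the two benzyl ethers; the unactivated cyclopropane, the tertiary alkyl aryl ether and the diarylmethine C–C bonds should be stable.

Step 19
Reactants: 29 bis(deformyl)psiguadial A
Product: 30 psiguadial A
Conditions: Cl2CHOMe, TiCl4, CH2Cl2, −78 → 0 °C; aqueous work-up
Reagents that add atoms: dichloromethyl methyl ether, COC(Cl)Cl; water, O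
Why: Rieche formylation: the titanium phenoxide directs Cl2CHOMe to the two free ring positions, each ortho and para to oxygen, and hydrolysis of the chloro ethers gives the dialdehyde.

**Compound list**

1 | (R)-but-3-yn-2-ol | C[C@@H](O)C#C | starting material
2 | (R)-but-3-yn-2-yl methanesulfonate | C[C@@H](OS(C)(=O)=O)C#C | intermediate
3 | pent-3-yn-1-ol | CC#CCCO | starting material
4 | pent-3-ynal | CC#CCC=O | intermediate
5 | (3S,4R)-3-methylocta-1,6-diyn-4-ol | CC#CC[C@@H](O)[C@@H](C)C#C | intermediate
6 | triethyl{[(3S,4R)-3-methylocta-1,6-diyn-4-yl]oxy}silane | CC#CC[C@@H](O[Si](CC)(CC)CC)[C@@H](C)C#C | intermediate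
7 | 2-bromopropene | CC(Br)=C | starting material
8 | triethyl{[(5S,6R)-2,5-dimethyldec-1-ene-3,8-diyn-6-yl]oxy}silane | CC#CC[C@@H](O[Si](CC)(CC)CC)[C@@H](C)C#CC(C)=C | intermediate
9 | zirconacyclopentadiene (Cp2Zr bonded to C10 and C6; OTES and 4-CH3 cis) | CC1=C2C[C@@H](O[Si](CC)(CC)CC)[C@@H](C)C2=C(C(C)=C)[Zr]1(C1C=CC=C1)C1C=CC=C1 | intermediate
10 | triethyl{[(1R,2S,3E,4E)-4-ethylidene-2-methyl-3-(2-methylprop-2-en-1-ylidene)cyclopentyl]oxy}silane | C/C=C1\C[C@@H](O[Si](CC)(CC)CC)[C@@H](C)/C1=C\C(C)=C | intermediate
11 | 2-methoxyallyl bromide (3-bromo-2-methoxyprop-1-ene) | COC(=C)CBr | starting material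
12 | enol ether cycloadduct (8-methoxy-6-isopropenyl-4,10-dimethyl-3-triethylsilyloxyhydroazula-1(5),8-diene; one enol ether regioisomer shown) | C[C@H]1C=C(OC)C[C@H](C3=C1C[C@@H](O[Si](CC)(CC)CC)[C@H]3C)C(C)=C | intermediate
13 | 3-hydroxy-6-isopropenyl-4,10-dimethylhydroazul-1(5)-en-8-one | C[C@H]1CC(=O)C[C@H](C3=C1C[C@@H](O)[C@H]3C)C(C)=C | intermediate
14 | 6-(2-chloropropan-2-yl)-3-hydroxy-4,10-dimethylhydroazul-1(5)-en-8-one | C[C@H]1CC(=O)C[C@H](C3=C1C[C@@H](O)[C@H]3C)C(C)(C)Cl | intermediate
15 | 3-hydroxyaromadendr-1(5)-en-8-one | C[C@H]1CC(=O)[C@@H]2[C@H](C3=C1C[C@@H](O)[C@H]3C)C2(C)C | intermediate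
16 | aromadendr-1(5)-en-3-ol | C[C@H]1CC[C@@H]2[C@H](C3=C1C[C@@H](O)[C@H]3C)C2(C)C | intermediate
17 | aromadendr-1(5)-en-3-one | C[C@H]1CC[C@@H]2[C@H](C3=C1CC(=O)[C@H]3C)C2(C)C | intermediate
18 | aromadendr-1-en-3-one | C[C@H]1CC[C@@H]2[C@H]([C@@H]3[C@H](C)C(=O)C=C31)C2(C)C | intermediate
19 | 3,5-bis(benzyloxy)phenol | Oc1cc(OCc2ccccc2)cc(OCc2ccccc2)c1 | starting material
20 | 3,5-bis(benzyloxy)-2-[(dimethylamino)methyl]phenol | CN(C)Cc1c(O)cc(OCc2ccccc2)cc1OCc1ccccc1 | intermediate
21 | [2,4-bis(benzyloxy)-6-hydroxybenzyl]trimethylammonium iodide | C[N+](C)(C)Cc1c(O)cc(OCc2ccccc2)cc1OCc1ccccc1.[I-] | intermediate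
22 | 3,5-bis(benzyloxy)-6-methylenecyclohexa-2,4-dien-1-one (o-quinone methide) | C=C1C(=O)C=C(OCc2ccccc2)C=C1OCc1ccccc1 | intermediate
23 | 4-[2,4-bis(benzyloxy)-6-hydroxybenzyl]aromadendr-1-en-3-one (benzyl group trans to C6) | C[C@H]1CC[C@@H]2[C@H]([C@@H]3[C@@](C)(Cc4c(O)cc(OCc5ccccc5)cc4OCc4ccccc4)C(=O)C=C31)C2(C)C | intermediate
24 | bridged ketone (oxepane closed between the phenolic oxygen and C1; C3 ketone) | C[C@H]1CC[C@@H]2[C@H]([C@@H]3[C@]4(C)C(=O)C[C@@]31Oc1cc(OCc5ccccc5)cc(OCc5ccccc5)c1C4)C2(C)C | intermediate
25 | tosylhydrazone of 24 (C=N geometry not defined) | C[C@H]1CC[C@@H]2[C@H]([C@@H]3[C@]4(C)C(=NNS(=O)(=O)c5ccc(C)cc5)C[C@@]31Oc1cc(OCc5ccccc5)cc(OCc5ccccc5)c1C4)C2(C)C | intermediate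
26 | bridged ether (3-deoxo-24) | C[C@H]1CC[C@@H]2[C@H]([C@@H]3[C@]4(C)CC[C@@]31Oc1cc(OCc5ccccc5)cc(OCc5ccccc5)c1C4)C2(C)C | intermediate
27 | C1′-methoxy bridged ether | C[C@H]1CC[C@@H]2[C@H]([C@@H]3[C@]4(C)CC[C@@]31Oc1cc(OCc5ccccc5)cc(OCc5ccccc5)c1[C@@H]4OC)C2(C)C | intermediate
28 | O,O′-dibenzyl bis(deformyl)psiguadial A | C[C@H]1CC[C@@H]2[C@H]([C@@H]3[C@]4(C)CC[C@@]31Oc1cc(OCc5ccccc5)cc(OCc5ccccc5)c1[C@@H]4c1ccccc1)C2(C)C | intermediate
29 | bis(deformyl)psiguadial A | C[C@H]1CC[C@@H]2[C@H]([C@@H]3[C@]4(C)CC[C@@]31Oc1cc(O)cc(O)c1[C@@H]4c1ccccc1)C2(C)C | intermediate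
30 | psiguadial A | C[C@H]1CC[C@@H]2[C@H]([C@@H]3[C@]4(C)CC[C@@]31Oc1c(C=O)c(O)c(C=O)c(O)c1[C@@H]4c1ccccc1)C2(C)C | target

**Totals and risks**

Total step count: 19
Longest linear sequence: 16 steps (steps 1, 3–11, 14–19)

Steps most likely to fail:

Step 7. The cation may add stepwise and the intermediate allyl cation may then lose a proton or close to a five-membered ring; the silver salt and acid may also degrade the polyene, and facial control may be incomplete. The fallback generates the three-carbon unit reductively on iron in place of halide abstraction. It sets out from 10: Fe2(CO)9 and 1,1,3,3-tetrabromoacetone in benzene at 60 °C should give the 7,9-dibromo ketone F1, Zn–Cu couple with NH4Cl in MeOH should remove both bromines to give the silyl-protected ketone F2, and 1 M HCl in THF brings the sequence back to the route at 13.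

Step 11. Enolisation toward C4 may compete and move the double bond to C4=C5, which would remove the C4 hydrogen needed in step 14 and flatten C5. Too long an exposure may also epimerise C10 through the exocyclic dienamine. The fallback sets C5 kinetically and avoids any equilibration. It sets out from 16: Mitsunobu inversion (4-nitrobenzoic acid, PPh3, DIAD) should give the inverted ester F3, and K2CO3 in MeOH the epimeric alcohol F4. Hydroxyl-directed hydrogenation with [Ir(cod)(PCy3)(py)]PF6 and H2 should then deliver hydrogen to C1 and C5 from the face of the hydroxyl group and of C11 to give the saturated alcohol F5. DMP gives the ketone F6, LDA and TMSCl at −78 °C the less substituted silyl enol ether F7, and Saegusa–Ito oxidation with Pd(OAc)2 in MeCN brings the sequence back to the route at 18.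

Step 14. Proton transfer between the phenolic ammonium salt and the kinetic enolate, or slow release of the o-quinone methide at low temperature, may scramble the enolate so that C-alkylation at C4 fails; the oxa-Michael closure may also stop short of completion. The fallback replaces enolate chemistry by a cycloaddition. It sets out from 18: LDA and TMSCl should give the cross-conjugated silyl dienol ether F8. Heating F8 with Mannich base 20 in toluene at 110 °C releases 22, which should add to the C3=C4 enol ether in an inverse-demand hetero-Diels–Alder reaction on the face opposite to C6 to give the chroman silyl ketal F9. Aqueous TFA in THF opens F9 to 23, and K2CO3 in MeOH brings the sequence back to the route at 24.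

**Further compounds**

F1 | step 7 | 7,9-dibromo-6-isopropenyl-4,10-dimethyl-3-triethylsilyloxyhydroazul-1(5)-en-8-one (bromine-bearing carbons not defined) | C[C@H]1C(Br)C(=O)C(Br)[C@H](C3=C1C[C@@H](O[Si](CC)(CC)CC)[C@H]3C)C(C)=C
F2 | step 7 | triethylsilyl ether of 13 | C[C@H]1CC(=O)C[C@H](C3=C1C[C@@H](O[Si](CC)(CC)CC)[C@H]3C)C(C)=C
F3 | step 11 | 4-nitrobenzoate of 3-epi-16 | C[C@H]1CC[C@@H]2[C@H](C3=C1C[C@H](OC(=O)c4ccc(cc4)[N+]([O-])=O)[C@H]3C)C2(C)C
F4 | step 11 | 3-epi-16 (3-OH trans to 4-CH3) | C[C@H]1CC[C@@H]2[C@H](C3=C1C[C@H](O)[C@H]3C)C2(C)C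
F5 | step 11 | aromadendran-3-ol with H-1, H-5 and 3-OH on the face of C11 | C[C@H]1CC[C@@H]2[C@H]([C@@H]3[C@H](C)[C@@H](O)C[C@@H]31)C2(C)C
F6 | step 11 | aromadendran-3-one with H-1 and H-5 on the face of C11 | C[C@H]1CC[C@@H]2[C@H]([C@@H]3[C@H](C)C(=O)C[C@@H]31)C2(C)C
F7 | step 11 | 3-(trimethylsilyloxy)aromadendr-2-ene | C[C@H]1CC[C@@H]2[C@H]([C@@H]3[C@H](C)C(O[Si](C)(C)C)=C[C@@H]31)C2(C)C
F8 | step 14 | 3-(trimethylsilyloxy)aromadendra-1,3-diene | C[C@H]1CC[C@@H]2[C@H]([C@@H]3C(C)=C(O[Si](C)(C)C)C=C31)C2(C)C
F9 | step 14 | chroman silyl ketal (aryl oxygen on C3, C1′ on C4, both trans to C6; C1=C2 retained) | C[C@H]1CC[C@@H]2[C@H]([C@@H]3[C@@]4(C)Cc5c(OCc6ccccc6)cc(OCc6ccccc6)cc5O[C@@]4(O[Si](C)(C)C)C=C31)C2(C)C
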